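**Assumption:** the SMILES is read as epicatechin-(4β→6)-epiafzelechin-(4β→8)-epicatechin-(4β→6)-epicatechin, all four units (2R,3R) and all three interflavan bonds 3,4-trans. The units are called A (top), B (epiafzelechin), C and D (terminal) below.

## Retrosynthetic overview

1. Last C–C bond: C4(B)–C8(C), by Friedel–Crafts coupling of an A–B electrophile (C4 masked as a cyclic boronate) with a C–D nucleophile; then global hydrogenolysis.
2. Unit B is not coupled in as a monomer but built onto unit A: one operation closes its pyran ring and a fused 1,3,2-dioxaborolane on an aryloxy α-hydroxy aldehyde.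
3. That aldehyde comes from the symmetric phloroglucinol adduct of unit A (fixes the 4→6 linkage) and a cis-glycidate (fixes C2 and C3 of B).
4. C–D: halogen-capped 4β→6 Friedel–Crafts coupling of two epicatechin units, then selective removal of the bromine cap on C.
5. Ring order: pyran rings of A, C and D come from (−)-epicatechin; the pyran ring of B and the boronate ring form together in step 12.

## Route

Step 1
Reactants: 1 (−)-epicatechin
Product: 2 5,7,3',4'-tetra-O-benzyl-(−)-epicatechin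
Conditions: BnBr (4.4 equiv), K2CO3 (5 equiv), DMF, 0 °C to rt, argon
Reagents that add atoms: benzyl bromide, BrCc1ccccc1
Why: Williamson etherification in which K2CO3 deprotonates only the four phenols, so the secondary 3-OH stays free and C2/C3 are untouched.

Step 2
Reactants: 2 5,7,3',4'-tetra-O-benzyl-(−)-epicatechin
Product: 3 8-bromo-5,7,3',4'-tetra-O-benzylepicatechin
Conditions: NBS (1.05 equiv), CH2Cl2, −45 °C to rt
Reagents that add atoms: N-bromosuccinimide, BrN1C(=O)CCC1=O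
Why: Electrophilic aromatic bromination at C8, the most accessible activated position of ring A (next to the ring oxygen), which installs the cap that later blocks self-condensation.

Step 3
Reactants: 3 8-bromo-5,7,3',4'-tetra-O-benzylepicatechin
Product: 4 8-bromo-4β-(2-ethoxyethoxy)-5,7,3',4'-tetra-O-benzylepicatechin
Conditions: DDQ (2 equiv), 2-ethoxyethanol (10 equiv), CH2Cl2, rt
Reagents that add atoms: 2-ethoxyethanol, CCOCCO
Why: DDQ benzylic oxidation (hydride abstraction at C4 to the ring-A-stabilised cation) and capture by the alcohol anti to the 3-OH gives the 4β ether; C2 and C3 are unchanged.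

Step 4
Reactants: 2 5,7,3',4'-tetra-O-benzyl-(−)-epicatechin
Product: 5 8-chloro-5,7,3',4'-tetra-O-benzylepicatechin
Conditions: NCS (1.1 equiv), CH2Cl2, 0 °C to rt
Reagents that add atoms: N-chlorosuccinimide, ClN1C(=O)CCC1=O
Why: Electrophilic aromatic chlorination with the same C8 preference as bromination, giving a nucleophile whose only free ring-A position is C6 and whose cap survives organolithium treatment.

Step 5
Reactants: 4 8-bromo-4β-(2-ethoxyethoxy)-5,7,3',4'-tetra-O-benzylepicatechin; 5 8-chloro-5,7,3',4'-tetra-O-benzylepicatechin (3 equiv, excess recovered)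
Product: 6 [8-bromo-tetra-O-benzylepicatechin]-(4β→6)-[8-chloro-tetra-O-benzylepicatechin]
Conditions: Me3SiOTf (0.5 equiv), CH2Cl2, 4 Å molecular sieves, −40 to −20 °C; aq. NaHCO3
Reagents that add atoms: none
Why: Lewis-acid Friedel–Crafts coupling through the C4 cation of 4 with both C8 positions halogen-capped, so the bond must form at C6 of 5, and attack anti to the 3-OH of the 2,3-cis electrophile sets C4 as 4β.

Step 6
Reactants: 6 [8-bromo-tetra-O-benzylepicatechin]-(4β→6)-[8-chloro-tetra-O-benzylepicatechin]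
Product: 7 tetra-O-benzylepicatechin-(4β→6)-[8-chloro-tetra-O-benzylepicatechin]
Conditions: t-BuLi (4.5 equiv), THF, −78 °C, 20 min; MeOH, −78 °C to rt
Reagents that add atoms: none
Why: Chemoselective bromine–lithium exchange (the aryl chloride does not exchange at −78 °C) followed by protonation frees C8 of unit C while D stays capped; no stereocentre is involved.

Step 7
Reactants: 4 8-bromo-4β-(2-ethoxyethoxy)-5,7,3',4'-tetra-O-benzylepicatechin; 8 phloroglucinol (5 equiv)
Product: 9 8-bromo-5,7,3',4'-tetra-O-benzylepicatechin-(4β→2)-phloroglucinol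
Conditions: Me3SiOTf (0.3 equiv), THF–CH2Cl2 1:4, −40 to 0 °C, argon
Reagents that add atoms: none
Why: Friedel–Crafts coupling with symmetric phloroglucinol, whose three ring positions are equivalent so no regiochemical question arises, with anti attack giving 4β.

Step 8
Reactants: 10 4-(benzyloxy)benzaldehyde; 11 ethyl 2-(diphenoxyphosphoryl)acetate
Product: 12 ethyl (Z)-3-[4-(benzyloxy)phenyl]prop-2-enoate
Conditions: NaH, THF, −78 to 0 °C
Reagents that add atoms: none
Why: Ando variant of the Horner–Wadsworth–Emmons olefination, in which the diaryl phosphonate gives the Z-cinnamate under kinetic control (about 9:1, minor E isomer removed by chromatography).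

Step 9
Reactants: 12 ethyl (Z)-3-[4-(benzyloxy)phenyl]prop-2-enoate
Product: 13 ethyl (2S,3S)-3-[4-(benzyloxy)phenyl]oxirane-2-carboxylate (cis)
Conditions: (S,S)-(salen)MnCl (C36H52ClMnN2O2, trivalent manganese, 6 mol %), aq. NaOCl (pH 11.3), 4-phenylpyridine N-oxide (0.25 equiv), CH2Cl2, 4 °C
Reagents that add atoms: sodium hypochlorite, [Na+].[O-]Cl
Why: Jacobsen–Katsuki epoxidation of a cis-cinnamate, where the (S,S) catalyst gives the (2S,3S)-cis-glycidate (the antipode of the product known from the (R,R) catalyst); minor trans epoxide is separated.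

Step 10
Reactants: 9 8-bromo-5,7,3',4'-tetra-O-benzylepicatechin-(4β→2)-phloroglucinol; 13 ethyl (2S,3S)-3-[4-(benzyloxy)phenyl]oxirane-2-carboxylate
Product: 15 ethyl (2S,3R)-3-[4-(benzyloxy)phenyl]-2-hydroxy-3-{3,5-bis(benzyloxy)-4-[8-bromo-5,7,3',4'-tetra-O-benzylepicatechin-4β-yl]phenoxy}propanoate, via para-monoether diphenol 14 (not isolated)
Conditions: Cs2CO3 (1.2 equiv), DMF, 60 °C, argon; then BnBr (2.5 equiv), Cs2CO3 (2.5 equiv), rt
Reagents that add atoms: benzyl bromide, BrCc1ccccc1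
Why: Phenoxide SN2 opening of the glycidate at the benzylic carbon with inversion (3S to 3R) sets the future C2 of unit B while the ester-bearing carbon keeps its configuration as the future C3; the para hydroxyl reacts because the two ortho hydroxyls are shielded by the flavanyl group, and these are then benzylated in the same pot (Williamson).

Step 11
Reactants: 15 the ester from step 10
Product: 16 (2S,3R)-3-[4-(benzyloxy)phenyl]-2-hydroxy-3-{3,5-bis(benzyloxy)-4-[8-bromo-5,7,3',4'-tetra-O-benzylepicatechin-4β-yl]phenoxy}propanal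
Conditions: i-Bu2AlH (5 equiv), CH2Cl2, −78 °C; MeOH, then aq. KNaC4H4O6; used crude at once
Reagents that add atoms: none
Why: DIBAL-H half-reduction of an α-hydroxy ester, where the chelated aluminium hemiacetal survives at −78 °C and releases the aldehyde only on work-up; both stereocentres are untouched.

Step 12
Reactants: 16 the α-hydroxy aldehyde from step 11; 17 phenylboronic acid
Product: 19 cyclic 3,4-O-phenylboronate of [8-bromo-tetra-O-benzylepicatechin]-(4β→6)-[5,7,4'-tri-O-benzyl-2,3-cis-3,4-cis-flavan-3,4-diol], via boronic monoester 18 (not isolated)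
Conditions: PhB(OH)2 (1.2 equiv), PhCO2H (10 mol %), 4 Å molecular sieves, toluene, rt to 45 °C
Reagents that add atoms: none
Why: Proposed new method: the boronic acid esterifies the α-hydroxyl, activates the neighbouring aldehyde intramolecularly, and the electron-rich ring attacks it ortho to the ether oxygen in a six-membered Friedel–Crafts hydroxyalkylation whose new C4 alkoxide is captured on boron in the same event, so the pyran ring of unit B and the cis-fused 1,3,2-dioxaborolane form together with C2/C3 carried over unchanged from 16 and the C4 oxygen necessarily cis to the C3 oxygen; the closest known reaction type is the Nagata phenylboronic-acid-templated ortho-hydroxyalkylation of phenols with aldehydes to 1,3,2-benzodioxaborins.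

Step 13
Reactants: 19 the A–B cyclic boronate; 7 tetra-O-benzylepicatechin-(4β→6)-[8-chloro-tetra-O-benzylepicatechin] (2.5 equiv, excess recovered)
Product: 20 pentadeca-O-benzyl [8-bromo-epicatechin]-(4β→6)-epiafzelechin-(4β→8)-epicatechin-(4β→6)-[8-chloro-epicatechin]
Conditions: Me3SiOTf (0.5 equiv), 4 Å molecular sieves, CH2Cl2, −78 to −30 °C; aq. NaHCO3
Reagents that add atoms: none
Why: Proposed new method: the Lewis acid ionises the benzylic C4–O–B bond so that the boronate acts as the leaving group, and Friedel–Crafts attack by C8 of unit C of 7 (the most reactive free position, C8 of D being capped) anti to the 3-O–boron substituent gives the 4β interflavan bond, boron being lost on aqueous work-up; the closest known reaction types are Lewis-acid substitution of 1,3,2-benzodioxaborins and the coupling of 4-alkoxyflavan-3-ols.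

Step 14
Reactants: 20 the protected tetramer
Product: 21 epicatechin-(4β→6)-epiafzelechin-(4β→8)-epicatechin-(4β→6)-epicatechin (target)
Conditions: H2 (1–3 atm), Pd(OH)2/C, Et3N (6 equiv), THF–MeOH–H2O, rt; Sephadex LH-20
Reagents that add atoms: none
Why: Catalytic hydrogenolysis removes the fifteen benzyl ethers and both aryl halides (amine-promoted hydrodehalogenation) without touching the stereocentres or the interflavan bonds.

## Compound list

1 | (−)-epicatechin, (2R,3R)-2-(3,4-dihydroxyphenyl)chromane-3,5,7-triol | O[C@@H]1Cc2c(O)cc(O)cc2O[C@@H]1c1ccc(O)c(O)c1 | starting material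
2 | 5,7,3',4'-tetra-O-benzyl-(−)-epicatechin (2R,3R, 3-OH free) | O[C@@H]1Cc2c(OCc3ccccc3)cc(OCc3ccccc3)cc2O[C@@H]1c1ccc(OCc2ccccc2)c(OCc2ccccc2)c1 | intermediate
3 | 8-bromo-5,7,3',4'-tetra-O-benzylepicatechin (2R,3R) | O[C@@H]1Cc2c(OCc3ccccc3)cc(OCc3ccccc3)c(Br)c2O[C@@H]1c1ccc(OCc2ccccc2)c(OCc2ccccc2)c1 | intermediate
4 | 8-bromo-4β-(2-ethoxyethoxy)-5,7,3',4'-tetra-O-benzylepicatechin (2,3-cis, 3,4-trans) | CCOCCO[C@H]1c2c(OCc3ccccc3)cc(OCc3ccccc3)c(Br)c2O[C@H](c2ccc(OCc3ccccc3)c(OCc3ccccc3)c2)[C@@H]1O | intermediate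
5 | 8-chloro-5,7,3',4'-tetra-O-benzylepicatechin (2R,3R) | O[C@@H]1Cc2c(OCc3ccccc3)cc(OCc3ccccc3)c(Cl)c2O[C@@H]1c1ccc(OCc2ccccc2)c(OCc2ccccc2)c1 | intermediate
6 | [8-bromo-tetra-O-benzylepicatechin]-(4β→6)-[8-chloro-tetra-O-benzylepicatechin] | Brc1c(OCc2ccccc2)cc(OCc2ccccc2)c2c1O[C@H](c1ccc(OCc3ccccc3)c(OCc3ccccc3)c1)[C@H](O)[C@H]2c1c(OCc2ccccc2)c(Cl)c2c(c1OCc1ccccc1)C[C@@H](O)[C@@H](c1ccc(OCc3ccccc3)c(OCc3ccccc3)c1)O2 | intermediate
7 | tetra-O-benzylepicatechin-(4β→6)-[8-chloro-tetra-O-benzylepicatechin] (C8 of upper unit free) | c1c(OCc2ccccc2)cc(OCc2ccccc2)c2c1O[C@H](c1ccc(OCc3ccccc3)c(OCc3ccccc3)c1)[C@H](O)[C@H]2c1c(OCc2ccccc2)c(Cl)c2c(c1OCc1ccccc1)C[C@@H](O)[C@@H](c1ccc(OCc3ccccc3)c(OCc3ccccc3)c1)O2 | intermediate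
8 | phloroglucinol (benzene-1,3,5-triol) | Oc1cc(O)cc(O)c1 | starting material
9 | 8-bromo-5,7,3',4'-tetra-O-benzylepicatechin-(4β→2)-phloroglucinol (4β-(2,4,6-trihydroxyphenyl) derivative) | Oc1cc(O)c([C@H]2c3c(OCc4ccccc4)cc(OCc4ccccc4)c(Br)c3O[C@H](c3ccc(OCc4ccccc4)c(OCc4ccccc4)c3)[C@@H]2O)c(O)c1 | intermediate
10 | 4-(benzyloxy)benzaldehyde | O=Cc1ccc(OCc2ccccc2)cc1 | starting material
11 | ethyl 2-(diphenoxyphosphoryl)acetate | CCOC(=O)CP(=O)(Oc1ccccc1)Oc1ccccc1 | starting material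
12 | ethyl (Z)-3-[4-(benzyloxy)phenyl]prop-2-enoate | CCOC(=O)/C=C\c1ccc(OCc2ccccc2)cc1 | intermediate
13 | ethyl (2S,3S)-3-[4-(benzyloxy)phenyl]oxirane-2-carboxylate (cis) | CCOC(=O)[C@H]1O[C@H]1c1ccc(OCc2ccccc2)cc1 | intermediate
14 | ethyl (2S,3R)-3-[4-(benzyloxy)phenyl]-2-hydroxy-3-{3,5-dihydroxy-4-[8-bromo-tetra-O-benzylepicatechin-4β-yl]phenoxy}propanoate | CCOC(=O)[C@@H](O)[C@H](Oc1cc(O)c([C@H]2c3c(OCc4ccccc4)cc(OCc4ccccc4)c(Br)c3O[C@H](c3ccc(OCc4ccccc4)c(OCc4ccccc4)c3)[C@@H]2O)c(O)c1)c1ccc(OCc2ccccc2)cc1 | intermediate (not isolated)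
15 | ethyl (2S,3R)-3-[4-(benzyloxy)phenyl]-2-hydroxy-3-{3,5-bis(benzyloxy)-4-[8-bromo-tetra-O-benzylepicatechin-4β-yl]phenoxy}propanoate | CCOC(=O)[C@@H](O)[C@H](Oc1cc(OCc2ccccc2)c([C@H]2c3c(OCc4ccccc4)cc(OCc4ccccc4)c(Br)c3O[C@H](c3ccc(OCc4ccccc4)c(OCc4ccccc4)c3)[C@@H]2O)c(OCc2ccccc2)c1)c1ccc(OCc2ccccc2)cc1 | intermediate
16 | (2S,3R)-3-[4-(benzyloxy)phenyl]-2-hydroxy-3-{3,5-bis(benzyloxy)-4-[8-bromo-tetra-O-benzylepicatechin-4β-yl]phenoxy}propanal | O=C[C@@H](O)[C@H](Oc1cc(OCc2ccccc2)c([C@H]2c3c(OCc4ccccc4)cc(OCc4ccccc4)c(Br)c3O[C@H](c3ccc(OCc4ccccc4)c(OCc4ccccc4)c3)[C@@H]2O)c(OCc2ccccc2)c1)c1ccc(OCc2ccccc2)cc1 | intermediate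
17 | phenylboronic acid | OB(O)c1ccccc1 | starting material
18 | O-[hydroxy(phenyl)boranyl] monoester of 16 at the 2-hydroxyl | O=C[C@@H](OB(O)c1ccccc1)[C@H](Oc1cc(OCc2ccccc2)c([C@H]2c3c(OCc4ccccc4)cc(OCc4ccccc4)c(Br)c3O[C@H](c3ccc(OCc4ccccc4)c(OCc4ccccc4)c3)[C@@H]2O)c(OCc2ccccc2)c1)c1ccc(OCc2ccccc2)cc1 | intermediate (not isolated)
19 | cyclic 3,4-O-phenylboronate (cis-fused 2-phenyl-1,3,2-dioxaborolane) of [8-bromo-tetra-O-benzylepicatechin]-(4β→6)-[5,7,4'-tri-O-benzyl-(2R,3R)-2,3-cis-3,4-cis-flavan-3,4-diol] | c1ccccc1COc1ccc([C@H]2Oc3cc(OCc4ccccc4)c([C@H]4c5c(OCc6ccccc6)cc(OCc6ccccc6)c(Br)c5O[C@H](c5ccc(OCc6ccccc6)c(OCc6ccccc6)c5)[C@@H]4O)c(OCc4ccccc4)c3[C@H]3OB(c4ccccc4)O[C@H]32)cc1 | intermediate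
20 | pentadeca-O-benzyl [8-bromo-epicatechin]-(4β→6)-epiafzelechin-(4β→8)-epicatechin-(4β→6)-[8-chloro-epicatechin] | c1ccccc1COc1ccc([C@H]2Oc3cc(OCc4ccccc4)c([C@H]4c5c(OCc6ccccc6)cc(OCc6ccccc6)c(Br)c5O[C@H](c5ccc(OCc6ccccc6)c(OCc6ccccc6)c5)[C@@H]4O)c(OCc4ccccc4)c3[C@H](c3c(OCc4ccccc4)cc(OCc4ccccc4)c4c3O[C@H](c3ccc(OCc5ccccc5)c(OCc5ccccc5)c3)[C@H](O)[C@H]4c3c(OCc4ccccc4)c(Cl)c4c(c3OCc3ccccc3)C[C@@H](O)[C@@H](c3ccc(OCc5ccccc5)c(OCc5ccccc5)c3)O4)[C@H]2O)cc1 | intermediate
21 | epicatechin-(4β→6)-epiafzelechin-(4β→8)-epicatechin-(4β→6)-epicatechin (CNP0103636.1) | Oc1ccc([C@H]2Oc3cc(O)c([C@H]4c5c(O)cc(O)cc5O[C@H](c5ccc(O)c(O)c5)[C@@H]4O)c(O)c3[C@H](c3c(O)cc(O)c4c3O[C@H](c3ccc(O)c(O)c3)[C@H](O)[C@H]4c3c(O)cc4c(c3O)C[C@@H](O)[C@@H](c3ccc(O)c(O)c3)O4)[C@H]2O)cc1 | target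

## Step count and risks

Total steps: 14. Longest linear sequence: 9 steps (1 → 2 → 3 → 4 → 9 → 15 → 16 → 19 → 20 → 21, i.e. steps 1, 2, 3, 7, 10, 11, 12, 13, 14).

**Step 10 (site-selective etherification).** Three phenols compete, phloroglucinol anions can also C-alkylate, and the p-alkoxybenzylic epoxide carbon may leak from clean inversion. The fallback sets out from 9 and returns at 15. Compound 9 is silylated with i-Pr3SiCl/imidazole, the bulky chloride taking only the unhindered para hydroxyl, to give the para-O-triisopropylsilyl ether F1. The two hindered ortho phenols are then benzylated (BnBr, Cs2CO3, DMF) to the bis-benzyl silyl ether F2, and Bu4NF removes the silyl group to give the mono-phenol F3. Its single phenoxide opens 13 (Cs2CO3, DMF, 60 °C) to give 15 with no site-selectivity question, at the cost of three extra steps.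

**Step 12 (boron-templated double ring closure).** This is unprecedented on such a substrate; the α-hydroxy aldehyde may epimerise or lose aryloxide, and the product may ionise at C4. The fallback sets out from 16 and returns at 20. Compound 16 is treated with HC(OMe)3 and camphorsulfonic acid in MeOH–CH2Cl2; the dimethyl acetal formed in situ ionises to the oxocarbenium ion and closes onto the ring in a Prins/Friedel–Crafts cyclisation. This gives the 4-methoxy-flavan-3-ol dimer F4 (pyran ring only; C4 epimers, both usable). F4 is a classical 4-alkoxy electrophile and couples with 7 under Me3SiOTf at −78 to −30 °C to give 20 directly.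

**Step 13 (fragment coupling through the boronate).** Ionisation of C4–O–B is unproven, the electrophile has a free C8 on unit B that can self-condense, and elimination to a flavene is possible. The fallback sets out from 19 and returns at 20. Compound 19 is opened with phenylmethanethiol and BF3·OEt2 at −20 °C (thiolysis-type capture anti to O3) to give the 4β-benzylthio ether F5, which is purified. F5 is then activated with the thiophilic salt AgBF4 in THF at 0 °C in the presence of 7 (2.5 equiv). The slow, near-neutral release of the C4 cation suppresses self-condensation and gives 20.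

## Further compounds

F1 | step 10 | para-O-triisopropylsilyl ether of 9 (silyl on the hydroxyl para to the flavanyl group) | CC(C)[Si](C(C)C)(C(C)C)Oc1cc(O)c([C@H]2c3c(OCc4ccccc4)cc(OCc4ccccc4)c(Br)c3O[C@H](c3ccc(OCc4ccccc4)c(OCc4ccccc4)c3)[C@@H]2O)c(O)c1
F2 | step 10 | 2,6-di-O-benzyl-4-O-triisopropylsilyl derivative of 9 | CC(C)[Si](C(C)C)(C(C)C)Oc1cc(OCc2ccccc2)c([C@H]2c3c(OCc4ccccc4)cc(OCc4ccccc4)c(Br)c3O[C@H](c3ccc(OCc4ccccc4)c(OCc4ccccc4)c3)[C@@H]2O)c(OCc2ccccc2)c1
F3 | step 10 | 4β-[2,6-bis(benzyloxy)-4-hydroxyphenyl]-8-bromo-5,7,3',4'-tetra-O-benzylepicatechin | Oc1cc(OCc2ccccc2)c([C@H]2c3c(OCc4ccccc4)cc(OCc4ccccc4)c(Br)c3O[C@H](c3ccc(OCc4ccccc4)c(OCc4ccccc4)c3)[C@@H]2O)c(OCc2ccccc2)c1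
F4 | step 12 | [8-bromo-tetra-O-benzylepicatechin]-(4β→6)-[4-methoxy-5,7,4'-tri-O-benzylepiafzelechin] (4β epimer drawn) | c1ccccc1COc1ccc([C@H]2Oc3cc(OCc4ccccc4)c([C@H]4c5c(OCc6ccccc6)cc(OCc6ccccc6)c(Br)c5O[C@H](c5ccc(OCc6ccccc6)c(OCc6ccccc6)c5)[C@@H]4O)c(OCc4ccccc4)c3[C@H](OC)[C@H]2O)cc1
F5 | step 13 | [8-bromo-tetra-O-benzylepicatechin]-(4β→6)-[4β-benzylthio-5,7,4'-tri-O-benzylepiafzelechin] | c1ccccc1COc1ccc([C@H]2Oc3cc(OCc4ccccc4)c([C@H]4c5c(OCc6ccccc6)cc(OCc6ccccc6)c(Br)c5O[C@H](c5ccc(OCc6ccccc6)c(OCc6ccccc6)c5)[C@@H]4O)c(OCc4ccccc4)c3[C@H](SCc4ccccc4)[C@H]2O)cc1
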